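Assumption: the target has no stereocentre and no hindered axis (ring B keeps an ortho H), so it is achiral and "single enantiomer" means the single constitutional isomer drawn. Compounds 1 and 4 are taken as catalogue chemicals.

**Retrosynthetic overview**
- Target 7 ⇒ tribromide 5 by removing the two ring-A bromines that sit para and ortho to OMe (late methoxy-directed bromination).
- 5 ⇒ ortho-quinone diazide 3 + 2-bromo-6-methoxyphenol 4 by cutting the diaryl ether C–O bond (carbene O–H insertion; the quinone C=O becomes the free ring-B OH).
- 3 ⇒ 2-amino-4,6-dibromophenol 1 (diazotisation).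
- No ring is formed: both benzene rings are bought, ring B with its bromines already in place.

**Route**

Step 1
Reactants: 1 2-amino-4,6-dibromophenol
Product: 3 2,4-dibromo-6-diazocyclohexa-2,4-dien-1-one, via diazonium chloride 2 (not isolated)
Conditions: NaNO2 (1.05 equiv), 2 M aq HCl/MeCN, 0 °C, 30 min; then NaHCO3 to pH 6–7, CH2Cl2 extraction, dark, concentrate below 30 °C (energetic solid, small batches)
Reagents that add atoms: sodium nitrite, [Na+].[O-]N=O
Why: Diazotisation of an ortho-aminophenol; the acidic 2-hydroxydiazonium ion loses its proton on neutralisation to give the neutral ortho-quinone diazide, and both bromines are meta to N2+ so they are not displaced.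

Step 2
Reactants: 3 2,4-dibromo-6-diazocyclohexa-2,4-dien-1-one; 4 2-bromo-6-methoxyphenol
Product: 5 2,4-dibromo-6-(2-bromo-6-methoxyphenoxy)phenol
Conditions: Rh2(esp)2 (1 mol%), 4 Å MS, PhCF3, 40 °C, dark; 3 added over 3 h to 4 (1.5 equiv)
Reagents that add atoms: none
Why: Proposed new method: Rh(II) strips N2 from 3 to give an electrophilic Rh-bound quinoid carbene at the former diazo carbon, the O–H of 4 adds to it to form an oxonium ylide, and a 1,4-proton shift to the neighbouring oxygen re-aromatises ring B, so the diaryl ether bond and the free ortho-OH arise in one step with both ring-B bromines already placed; the closest known reaction type is Rh(II)-carbenoid O–H insertion of α-diazo ketones into phenols together with Rh(II) carbene transfer from quinone diazides, which to my knowledge has not been shown for a halogenated benzo-ortho-quinone diazide and a 2,6-disubstituted halophenol to make a 2-aryloxyphenol.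

Step 3
Reactants: 5 2,4-dibromo-6-(2-bromo-6-methoxyphenoxy)phenol
Product: 7 2,4-dibromo-6-(2,3,5-tribromo-6-methoxyphenoxy)phenol, via tetrabromide 6 (not isolated)
Conditions: Br2 (2.2 equiv), AcOH, 20 → 60 °C; aq NaHSO3 quench
Reagents that add atoms: bromine, BrBr
Why: Electrophilic aromatic bromination: ring B has no free ortho or para site, and on ring A the methoxy group is the only conjugated donor (the bridging oxygen is twisted by its two ortho groups), so bromine enters para to OMe (giving 6) and then ortho to OMe, a site also para to the existing ring-A bromine, leaving the CH between two bromines untouched.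

**Compound list**
1 | 2-amino-4,6-dibromophenol | Nc1cc(Br)cc(Br)c1O | starting material
2 | 3,5-dibromo-2-hydroxybenzenediazonium chloride | Oc1c(Br)cc(Br)cc1[N+]#N.[Cl-] | intermediate (not isolated)
3 | 2,4-dibromo-6-diazocyclohexa-2,4-dien-1-one | O=C1C(Br)=CC(Br)=CC1=[N+]=[N-] | intermediate
4 | 2-bromo-6-methoxyphenol | COc1cccc(Br)c1O | starting material
5 | 2,4-dibromo-6-(2-bromo-6-methoxyphenoxy)phenol | COc1cccc(Br)c1Oc1cc(Br)cc(Br)c1O | intermediate
6 | 2,4-dibromo-6-(2,3-dibromo-6-methoxyphenoxy)phenol | COc1ccc(Br)c(Br)c1Oc1cc(Br)cc(Br)c1O | intermediate (not isolated)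
7 | 2,4-dibromo-6-(2,3,5-tribromo-6-methoxyphenoxy)phenol | COc1c(Br)cc(Br)c(Br)c1Oc1cc(Br)cc(Br)c1O | target

**Step count:** 3 steps in total; longest linear sequence 3 steps (1 → 3 → 5 → 7).

**Steps most likely to fail, with fallbacks**

Step 2 (the proposed new step). The risks are attack of the carbene on the free para carbon of 4 (C-arylation), Wolff ring contraction if light or heat reach 3, and carbene dimerisation. The fallback uses known chemistry, sets out from 4 and comes back at 5. SNAr of 4 on 2-fluorobenzaldehyde (K2CO3, DMF, 120 °C) gives 2-(2-bromo-6-methoxyphenoxy)benzaldehyde F2. Baeyer–Villiger oxidation with mCPBA (CH2Cl2, rt) gives 2-(2-bromo-6-methoxyphenoxy)phenyl formate F3. K2CO3 in MeOH cleaves the formate to 2-(2-bromo-6-methoxyphenoxy)phenol F4. Br2 (2.0 equiv, CH2Cl2, 0 °C) then brominates only the far more reactive free-phenol ring, para and then ortho to OH, through 4-bromo-2-(2-bromo-6-methoxyphenoxy)phenol F5 (not isolated), to give 5.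

Step 3. The risks are that the second ring-A bromine enters the CH para to the bridging oxygen instead of ortho to OMe, and over-bromination. The fallback brominates ring A before the coupling, with the phenol oxygen acylated so that OMe is the only director and isomers can be removed by crystallisation on a small molecule. It sets out from 4 and comes back at 7. Ac2O/pyridine gives 2-bromo-6-methoxyphenyl acetate F6. Br2 (2.2 equiv, AcOH, 50 °C) gives, through 2,3-dibromo-6-methoxyphenyl acetate F7 (not isolated), 2,3,5-tribromo-6-methoxyphenyl acetate F8, which is recrystallised. K2CO3 in MeOH gives 2,3,5-tribromo-6-methoxyphenol F9. F9 is coupled with 3 under the step 2 conditions to give 7 directly. This fallback still relies on the step 2 coupling; its deactivated, flanked para position also removes the C-arylation risk there.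

Step 1. The reaction itself is classical; the risk is isolating and storing the light-sensitive, energetic diazo oxide 3. The fallback stores a diazonium salt instead and releases 3 only in solution. It sets out from 1 and comes back at 3. t-BuONO and HBF4·OEt2 in EtOH at 0 °C, then Et2O, precipitate 3,5-dibromo-2-hydroxybenzenediazonium tetrafluoroborate F1, which is kept cold. Just before step 2, F1 is stirred in CH2Cl2 with cold aq NaHCO3, and the dried organic layer containing 3 is used without isolation.

**Further compounds**
F1 | step 1 | 3,5-dibromo-2-hydroxybenzenediazonium tetrafluoroborate | Oc1c(Br)cc(Br)cc1[N+]#N.F[B-](F)(F)F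
F2 | step 2 | 2-(2-bromo-6-methoxyphenoxy)benzaldehyde | COc1cccc(Br)c1Oc1ccccc1C=O
F3 | step 2 | 2-(2-bromo-6-methoxyphenoxy)phenyl formate | COc1cccc(Br)c1Oc1ccccc1OC=O
F4 | step 2 | 2-(2-bromo-6-methoxyphenoxy)phenol | COc1cccc(Br)c1Oc1ccccc1O
F5 | step 2 | 4-bromo-2-(2-bromo-6-methoxyphenoxy)phenol | COc1cccc(Br)c1Oc1cc(Br)ccc1O
F6 | step 3 | 2-bromo-6-methoxyphenyl acetate | COc1cccc(Br)c1OC(C)=O
F7 | step 3 | 2,3-dibromo-6-methoxyphenyl acetate | COc1ccc(Br)c(Br)c1OC(C)=O
F8 | step 3 | 2,3,5-tribromo-6-methoxyphenyl acetate | COc1c(Br)cc(Br)c(Br)c1OC(C)=O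
F9 | step 3 | 2,3,5-tribromo-6-methoxyphenol | COc1c(Br)cc(Br)c(Br)c1O
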